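The cyclohexane is disconnected at C5–C6, the bond between the methyl-bearing tertiary carbinol C5 and the chain-bearing carbinol C6 that sits beside the gem-dimethyl carbon C1. The precursor is an acyclic alkynone: C5 is a methyl ketone and C6≡C7 an alkyne on the quaternary C1. A nickel-catalysed enantioselective reductive cyclisation forms the ring, the C5 stereocentre (as its silyl ether) and an exocyclic C6=C7 alkene in one operation. That alkene is the latent C6 carbinol: a singlet-oxygen ene reaction from the face opposite the C5 silyloxy group should install the trans C6–OH and the E C7=C8 bond together. Two Wittig reactions then build the polyenal.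

Key step: step 6

Remark (numbering): carotenoid numbering is used; ring C1 (C(CH3)2), C2–C4 (CH2), C5 (C(CH3)OH), C6 (C(OH) bearing the chain); chain C7 to C15, then C15′ back to the aldehyde carbon C10′.
Remark (assumption): racemic 2-methyl-2-vinyloxirane is used, so 8–12 are pairs of epimers at the side-chain carbinol (future C9); this centre becomes sp2 in step 8 and its configuration is without consequence.
Remark (assumption): the antipode of the P-stereogenic ligand in step 6 that gives 5R is assigned by a trial run with each antipode.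

Step 1
Reactants: 1 isobutyronitrile; 2 2-(3-chloropropyl)-2-methyl-1,3-dioxolane
Product: 3 2,2-dimethyl-5-(2-methyl-1,3-dioxolan-2-yl)pentanenitrile
Conditions: LiN(i-Pr)2, THF, −78 °C; then 2, DMPU, NaI (cat.), −78 °C → rt
Reagents that add atoms: none
Why: Nitrile-anion alkylation: the α-lithiated nitrile displaces the primary chloride (SN2) and so creates the quaternary carbon C1 with both methyl groups in place.

Step 2
Reactants: 3 2,2-dimethyl-5-(2-methyl-1,3-dioxolan-2-yl)pentanenitrile
Product: 5 2,2-dimethyl-5-(2-methyl-1,3-dioxolan-2-yl)pentanal, via N-aluminoaldimine 4 (not isolated)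
Conditions: i-Bu2AlH, toluene, −78 °C; then aq. KNaC4H4O6 (potassium sodium tartrate), rt
Reagents that add atoms: water, O
Why: Partial reduction of the hindered nitrile by i-Bu2AlH stops at the N-aluminoaldimine, which neutral aqueous work-up should hydrolyse to the aldehyde without opening the dioxolane.

Step 3
Reactants: 5 2,2-dimethyl-5-(2-methyl-1,3-dioxolan-2-yl)pentanal
Product: 6 2-(4,4-dimethylhex-5-yn-1-yl)-2-methyl-1,3-dioxolane
Conditions: Ohira–Bestmann reagent, K2CO3, MeOH, 0 °C → rt
Reagents that add atoms: dimethyl (1-diazo-2-oxopropyl)phosphonate, COP(=O)(OC)C(=[N+]=[N-])C(C)=O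
Why: Seyferth–Gilbert homologation in the Ohira–Bestmann version: the non-enolisable aldehyde is converted by the diazophosphonate anion into the terminal alkyne (C6≡C7) through a vinylidene carbene and a 1,2-hydrogen shift.

Step 4
Reactants: 6 2-(4,4-dimethylhex-5-yn-1-yl)-2-methyl-1,3-dioxolane; 7 2-methyl-2-vinyloxirane (racemic)
Product: 8 3,7,7-trimethyl-10-(2-methyl-1,3-dioxolan-2-yl)dec-1-en-5-yn-3-ol (racemic)
Conditions: n-BuLi, THF, −78 °C; then 7, DMPU, −20 °C → rt; H2O
Reagents that add atoms: none
Why: SN2 opening of the oxirane by the lithium acetylide at the unsubstituted ring carbon (no Lewis acid, so the tertiary allylic carbon and the SN2′ position should stay untouched) attaches C8–C11 as a tertiary vinyl carbinol, the precursor of the C9=C10–C11 unit.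

Step 5
Reactants: 8 3,7,7-trimethyl-10-(2-methyl-1,3-dioxolan-2-yl)dec-1-en-5-yn-3-ol
Product: 9 10-hydroxy-6,6,10-trimethyldodec-11-en-7-yn-2-one (racemic)
Conditions: pyridinium p-toluenesulfonate (cat.), acetone/H2O, 50 °C
Reagents that add atoms: water, O
Why: Acid-catalysed ketal hydrolysis with a pyridinium salt is mild enough to leave the tertiary allylic alcohol and the alkyne untouched and frees the methyl ketone (C5).

Step 6
Reactants: 9 10-hydroxy-6,6,10-trimethyldodec-11-en-7-yn-2-one
Product: 10 (E)-3-methyl-5-[(6R)-2,2,6-trimethyl-6-(triethylsilyloxy)cyclohexylidene]pent-1-en-3-ol (C3 epimers)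
Conditions: Ni(cod)2 (10 mol %), AntPhos [4-(anthracen-9-yl)-3-tert-butyl-2,3-dihydro-1,3-benzoxaphosphole, one antipode] (12 mol %), Et3SiH (3 equiv), 1,4-dioxane, rt → 50 °C
Reagents that add atoms: triethylsilane, CC[SiH](CC)CC
Why: Zerovalent nickel binds the alkyne and the ketone of 9 and undergoes oxidative cyclisation to an oxanickelacyclopentene, which forms the C5–C6 bond; σ-bond metathesis of the Ni–O bond with Et3SiH gives the O–SiEt3 ether and a nickel hydride, and C–H reductive elimination at C7 releases 10 and the catalyst. The closest known reaction type is the nickel-catalysed enantioselective reductive cyclisation of alkynones with silanes, applied here to an all-carbon tether with a quaternary propargylic carbon. The cyclohexane closes in the 6-exo-dig mode: the ketone carbon bonds to the proximal alkyne carbon C6 and the former triple bond stays exocyclic, whereas the 7-endo closure at C7 is disfavoured. The C5 stereocentre is set in the oxidative cyclisation, where the P-stereogenic ligand on nickel selects the face of the ketone; the antipode that gives 5R is used. Syn addition of C5 and H across the alkyne fixes the E geometry (C8 cis to C1); chemoselectivity is secured because the distant vinyl group cannot form an unstrained metallacycle with the alkyne, and the gem-dimethyl group at C1 favours the folded conformer needed for closure.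

Step 7
Reactants: 10 (E)-3-methyl-5-[(6R)-2,2,6-trimethyl-6-(triethylsilyloxy)cyclohexylidene]pent-1-en-3-ol
Product: 12 (1R,2R)-1-[(1E)-3-hydroxy-3-methylpenta-1,4-dien-1-yl]-2,6,6-trimethyl-2-(triethylsilyloxy)cyclohexan-1-ol (side-chain carbinol epimers), via allylic hydroperoxide 11 (not isolated)
Conditions: O2, hν (white LED), tetraphenylporphyrin (cat.), CH2Cl2, −30 °C; then PPh3, −30 °C → rt
Reagents that add atoms: dioxygen, O=O
Why: Schenck ene reaction of singlet oxygen: only C8 carries allylic hydrogens (C1 and C5 are fully substituted), so oxygen must bond to C6 and the double bond must move to C7=C8 (E); attack should occur on the ring face opposite the axial C5 silyloxy group and the axial C1 methyl, which sets C6 as R (5,6-trans), and PPh3 reduces the hydroperoxide without touching the stereocentre.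

Step 8
Reactants: 12 (1R,2R)-1-[(1E)-3-hydroxy-3-methylpenta-1,4-dien-1-yl]-2,6,6-trimethyl-2-(triethylsilyloxy)cyclohexan-1-ol
Product: 13 [(2E,4E)-5-[(1R,2R)-1,2-dihydroxy-2,6,6-trimethylcyclohexyl]-3-methylpenta-2,4-dien-1-yl]triphenylphosphonium bromide
Conditions: PPh3·HBr (1.1 equiv), MeOH, 0 °C → rt
Reagents that add atoms: triphenylphosphine hydrobromide, [Br-].[PH+](c1ccccc1)(c1ccccc1)c1ccccc1
Why: HBr ionises the doubly allylic tertiary C9 carbinol to a pentadienyl cation that PPh3 captures at the unhindered terminus C11 (allylic phosphonium synthesis from a vinyl carbinol, SN1′), which should give the conjugated 7E,9E salt and erase the C9 centre, while the acidic methanol also cleaves the tertiary triethylsilyl ether.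

Step 9
Reactants: 13 [(2E,4E)-5-[(1R,2R)-1,2-dihydroxy-2,6,6-trimethylcyclohexyl]-3-methylpenta-2,4-dien-1-yl]triphenylphosphonium bromide; 14 (2E,4E,6E)-2,7-dimethylocta-2,4,6-trienedial
Product: 15 (2E,4E,6E,8E,10E,12E)-13-[(1R,2R)-1,2-dihydroxy-2,6,6-trimethylcyclohexyl]-2,7,11-trimethyltrideca-2,4,6,8,10,12-hexaenal
Conditions: 14 (2.5 equiv), NaOMe (1.1 equiv, slow addition), MeOH/CH2Cl2, −10 °C → rt
Reagents that add atoms: none
Why: Wittig olefination of the semi-stabilised C15 ylide with one aldehyde group of the symmetrical dialdehyde (used in excess) forms C11=C12; the product enal is less electrophilic than 14, which limits double olefination, and any 11Z isomer should equilibrate thermally to E.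

Step 10
Reactants: 15 (2E,4E,6E,8E,10E,12E)-13-[(1R,2R)-1,2-dihydroxy-2,6,6-trimethylcyclohexyl]-2,7,11-trimethyltrideca-2,4,6,8,10,12-hexaenal; 16 (1,3-dioxolan-2-ylmethyl)triphenylphosphonium bromide
Product: 18 (2E,4E,6E,8E,10E,12E,14E)-15-[(1R,2R)-1,2-dihydroxy-2,6,6-trimethylcyclohexyl]-4,9,13-trimethylpentadeca-2,4,6,8,10,12,14-heptaenal, via dioxolane acetal 17 (not isolated)
Conditions: 16, t-BuOK, THF, 0 °C → rt; then aq. oxalic acid, THF, rt
Reagents that add atoms: water, O
Why: Wittig reaction with the acetal-masked formylmethylene ylide adds C11′ and C10′ without the over-homologation that a free formyl ylide risks, and mild aqueous acid should unmask the aldehyde and equilibrate the new conjugated C11′=C12′ bond to E.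

Compound list
1 | isobutyronitrile | CC(C)C#N | starting material
2 | 2-(3-chloropropyl)-2-methyl-1,3-dioxolane | CC1(CCCCl)OCCO1 | starting material
3 | 2,2-dimethyl-5-(2-methyl-1,3-dioxolan-2-yl)pentanenitrile | CC1(CCCC(C)(C)C#N)OCCO1 | intermediate
4 | N-(diisobutylalumino)aldimine of 5 | CC1(CCCC(C)(C)C=N[Al](CC(C)C)CC(C)C)OCCO1 | intermediate (not isolated)
5 | 2,2-dimethyl-5-(2-methyl-1,3-dioxolan-2-yl)pentanal | CC1(CCCC(C)(C)C=O)OCCO1 | intermediate
6 | 2-(4,4-dimethylhex-5-yn-1-yl)-2-methyl-1,3-dioxolane | CC1(CCCC(C)(C)C#C)OCCO1 | intermediate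
7 | 2-methyl-2-vinyloxirane (racemic) | CC1(C=C)CO1 | starting material
8 | 3,7,7-trimethyl-10-(2-methyl-1,3-dioxolan-2-yl)dec-1-en-5-yn-3-ol (racemic) | C=CC(C)(O)CC#CC(C)(C)CCCC1(C)OCCO1 | intermediate
9 | 10-hydroxy-6,6,10-trimethyldodec-11-en-7-yn-2-one (racemic) | C=CC(C)(O)CC#CC(C)(C)CCCC(C)=O | intermediate
10 | (E)-3-methyl-5-[(6R)-2,2,6-trimethyl-6-(triethylsilyloxy)cyclohexylidene]pent-1-en-3-ol (C3 epimers) | C=CC(C)(O)C/C=C1\C(C)(C)CCC[C@@]1(C)O[Si](CC)(CC)CC | intermediate
11 | (1R,2R)-2-hydroperoxy-2-[(1E)-3-hydroxy-3-methylpenta-1,4-dien-1-yl]-1,3,3-trimethylcyclohexyl triethylsilyl ether (side-chain carbinol epimers) | C=CC(C)(O)/C=C/[C@@]1(OO)C(C)(C)CCC[C@@]1(C)O[Si](CC)(CC)CC | intermediate (not isolated)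
12 | (1R,2R)-1-[(1E)-3-hydroxy-3-methylpenta-1,4-dien-1-yl]-2,6,6-trimethyl-2-(triethylsilyloxy)cyclohexan-1-ol (side-chain carbinol epimers) | C=CC(C)(O)/C=C/[C@@]1(O)C(C)(C)CCC[C@@]1(C)O[Si](CC)(CC)CC | intermediate
13 | [(2E,4E)-5-[(1R,2R)-1,2-dihydroxy-2,6,6-trimethylcyclohexyl]-3-methylpenta-2,4-dien-1-yl]triphenylphosphonium bromide | C/C(=C\C[P+](c1ccccc1)(c1ccccc1)c1ccccc1)/C=C/[C@@]2(O)C(C)(C)CCC[C@@]2(C)O.[Br-] | intermediate
14 | (2E,4E,6E)-2,7-dimethylocta-2,4,6-trienedial | O=C/C(C)=C/C=C/C=C(C)/C=O | starting material
15 | (2E,4E,6E,8E,10E,12E)-13-[(1R,2R)-1,2-dihydroxy-2,6,6-trimethylcyclohexyl]-2,7,11-trimethyltrideca-2,4,6,8,10,12-hexaenal | O=C/C(C)=C/C=C/C=C(C)/C=C/C=C(C)/C=C/[C@@]1(O)C(C)(C)CCC[C@@]1(C)O | intermediate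
16 | (1,3-dioxolan-2-ylmethyl)triphenylphosphonium bromide | [Br-].C(C1OCCO1)[P+](c1ccccc1)(c1ccccc1)c1ccccc1 | starting material
17 | (1R,2R)-1-[(1E,3E,5E,7E,9E,11E)-14-(1,3-dioxolan-2-yl)-3,7,12-trimethyltetradeca-1,3,5,7,9,11,13-heptaen-1-yl]-2,6,6-trimethylcyclohexane-1,2-diol (13E/13Z mixture) | O1CCOC1C=C/C(C)=C/C=C/C=C(C)/C=C/C=C(C)/C=C/[C@@]2(O)C(C)(C)CCC[C@@]2(C)O | intermediate (not isolated)
18 | (2E,4E,6E,8E,10E,12E,14E)-15-[(1R,2R)-1,2-dihydroxy-2,6,6-trimethylcyclohexyl]-4,9,13-trimethylpentadeca-2,4,6,8,10,12,14-heptaenal | O=C/C=C/C(C)=C/C=C/C=C(C)/C=C/C=C(C)/C=C/[C@@]1(O)C(C)(C)CCC[C@@]1(C)O | target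

Total step count: 10.
Longest linear sequence: 10 steps (1 and 2 to 18); 7, 14 and 16 are purchased and enter directly.

Steps most likely to fail

Step 6. The oxidative cyclisation at the alkyne carbon that carries the quaternary C1 may be slow with the bulky chiral ligand, so that hydrosilylation of the alkyne or of the ketone competes; the two faces of the dialkyl ketone may also be poorly distinguished. The fallback sets out from 9 and comes back at 10, and it obtains the stereocentre by resolution instead of asymmetric catalysis. Ni(cod)2 with the small achiral donor PBu3 and Et3SiH in THF should close 9 more readily to the racemic silyl ether F1 (same E alkene, both configurations at C5). Preparative chromatography on a chiral stationary phase (cellulose tris(3,5-dimethylphenylcarbamate)) then separates the 5R material, which is 10, from the 5S antipode; the two side-chain epimers of each are pooled.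

Step 7. The ene reaction may be slow at the crowded C6 terminus (physical quenching of singlet oxygen, radical rearrangement of the hydroperoxide on long irradiation), and facial selectivity may erode because the small oxidant feels the axial silyloxy group too little. The fallback sets out from 10 and comes back at 12; oxygen is delivered by a bulkier electrophile and the double bond is moved in a separate base step. mCPBA/NaHCO3 in CH2Cl2 at 0 °C should epoxidise the trisubstituted exocyclic alkene (the vinyl group is far less reactive) from the face opposite the silyloxy group and give the spiro-epoxide F2. Et2Al(NC9H18) (diethylaluminium 2,2,6,6-tetramethylpiperidide, excess, toluene, 0 °C) then removes a C8 hydrogen and opens the C7–O bond (epoxide to allylic alcohol isomerisation; C6 has no other β-hydrogen), which should give 12 with the E C7=C8 bond.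

Step 8. Under the protic acid the pentadienyl cation also places positive charge at C7 next to the C6 carbinol, so that semipinacol-type migration of a ring bond, cyclic ether formation or ionisation at C6 (epimerisation) may compete with capture by phosphorus. The fallback sets out from 12 and comes back at 13; the allylic transposition is run as a buffered SN2′ bromination and phosphorus is introduced by SN2 while the silyl ether is still in place. PBr3 with pyridine in Et2O at −30 °C should convert the tertiary vinyl carbinol into the primary allylic bromide F3. PPh3 in toluene at rt should give the silylated phosphonium bromide F4, and HF·pyridine in THF at 0 °C removes the triethylsilyl group to give 13.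

Further compounds
F1 | step 6 | racemic (E)-3-methyl-5-[2,2,6-trimethyl-6-(triethylsilyloxy)cyclohexylidene]pent-1-en-3-ol | C=CC(C)(O)C/C=C1\C(C)(C)CCCC1(C)O[Si](CC)(CC)CC
F2 | step 7 | spiro-epoxide of 10 at C6–C7, oxirane oxygen on the ring face opposite the C5 silyloxy group | C=CC(C)(O)C[C@H]1O[C@@]12C(C)(C)CCC[C@@]2(C)O[Si](CC)(CC)CC
F3 | step 8 | (1R,2R)-1-[(1E,3E)-5-bromo-3-methylpenta-1,3-dien-1-yl]-2,6,6-trimethyl-2-(triethylsilyloxy)cyclohexan-1-ol | C/C(=C\CBr)/C=C/[C@@]1(O)C(C)(C)CCC[C@@]1(C)O[Si](CC)(CC)CC
F4 | step 8 | [(2E,4E)-5-[(1R,2R)-1-hydroxy-2,6,6-trimethyl-2-(triethylsilyloxy)cyclohexyl]-3-methylpenta-2,4-dien-1-yl]triphenylphosphonium bromide | C/C(=C\C[P+](c1ccccc1)(c1ccccc1)c1ccccc1)/C=C/[C@@]2(O)C(C)(C)CCC[C@@]2(C)O[Si](CC)(CC)CC.[Br-]
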